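## Retrosynthetic overview

1. Target ⇐ lipase removal of a phenolic acetate ⇐ desilylation ⇐ acylation of the C-1 allylic alcohol with 4-acetoxybenzoyl chloride.
2. (1R)-Alcohol ⇐ ketoreductase reduction of the macrocyclic 2-en-1-one ⇐ oxidation of a Nozaki–Hiyama–Kishi product; closing the C1–C2 bond makes the 11-membered carbocycle, the only ring formed (the arene is bought).
3. Seco iodo-aldehyde ⇐ (E)-2-iodoalkene by hydrozirconation–iodination of a methyl alkyne; C-4 carbinol ⇐ Ru-catalysed asymmetric transfer hydrogenation of an ynone.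
4. Ynone ⇐ Weinreb amide + prop-1-ynylmagnesium bromide; quaternary C-5 ⇐ isobutyric acid dianion + primary iodide.
5. Iodide ⇐ (E)-homoallylic alcohol from Zr-catalysed carboalumination of silyl-protected pent-4-yn-1-ol and oxirane opening (sets C9=C10).

Assumption: locants follow the name (1R,2E,4R,9E)-4-hydroxy-2,5,5,9-tetramethylcycloundeca-2,9-dien-1-yl 4-hydroxybenzoate read from the SMILES; the (R)-selective ketoreductase of step 15 is taken from a commercial screening panel.

## Route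

Step 1
Reactants: 1 tert-butyldimethyl(pent-4-yn-1-yloxy)silane; 2 oxirane
Product: 4 (3E)-7-[(tert-butyldimethylsilyl)oxy]-4-methylhept-3-en-1-ol, via alkenyl-AlMe2 species 3 (not isolated)
Conditions: AlMe3 (2.5 equiv), Cp2ZrCl2 (0.25 equiv), CH2Cl2, 0 °C → rt; volatiles removed; n-BuLi (1.05 equiv), hexane/THF, −78 °C; then 2 (3 equiv), −78 → 0 °C; H2O work-up
Reagents that add atoms: trimethylaluminium C[Al](C)C
Why: Negishi zirconium-catalysed carboalumination adds Me and Al syn across the terminal alkyne with Me on the internal carbon, and the derived alkenylalanate opens oxirane with retention, so the (E)-C9=C10 olefin is fixed (no stereocentre formed).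

Step 2
Reactants: 4 (3E)-7-[(tert-butyldimethylsilyl)oxy]-4-methylhept-3-en-1-ol
Product: 5 tert-butyl({(4E)-7-[(4-methoxyphenyl)methoxy]-4-methylhept-4-en-1-yl}oxy)dimethylsilane
Conditions: NaH, 4-methoxybenzyl chloride, Bu4NI (cat.), THF/DMF, 0 °C → rt
Reagents that add atoms: 4-methoxybenzyl chloride COc1ccc(CCl)cc1
Why: Williamson etherification of the primary alkoxide proceeds by SN2 on the benzylic chloride while the silyl ether is inert to NaH.

Step 3
Reactants: 5 tert-butyl({(4E)-7-[(4-methoxyphenyl)methoxy]-4-methylhept-4-en-1-yl}oxy)dimethylsilane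
Product: 6 (4E)-7-[(4-methoxyphenyl)methoxy]-4-methylhept-4-en-1-ol
Conditions: TBAF, THF, 0 °C → rt
Reagents that add atoms: none
Why: Fluoride-driven desilylation frees the primary alcohol and leaves the benzylic ether and the alkene untouched.

Step 4
Reactants: 6 (4E)-7-[(4-methoxyphenyl)methoxy]-4-methylhept-4-en-1-ol
Product: 7 1-({[(3E)-7-iodo-4-methylhept-3-en-1-yl]oxy}methyl)-4-methoxybenzene
Conditions: I2, PPh3, imidazole, CH2Cl2, 0 °C → rt
Reagents that add atoms: iodine I-I
Why: Appel-type (Garegg–Samuelsson) iodination converts the primary alcohol into the iodide by SN2 on an alkoxyphosphonium ion without touching the trisubstituted alkene.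

Step 5
Reactants: 7 1-({[(3E)-7-iodo-4-methylhept-3-en-1-yl]oxy}methyl)-4-methoxybenzene; 8 2-methylpropanoic acid
Product: 10 (6E)-9-[(4-methoxyphenyl)methoxy]-2,2,6-trimethylnon-6-enoic acid, via dilithium enediolate 9 (not isolated)
Conditions: 8 (1.5 equiv), LiN(iPr)2 (commercial solution, 3.2 equiv), THF, 0 → 45 °C; then 7, 0 °C → rt; cold 1 M HCl
Reagents that add atoms: none
Why: Alkylation of the isobutyric acid dianion (carboxylic acid dianion alkylation) by SN2 on the unhindered primary iodide builds the quaternary C-5 and delivers the acid directly.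

Step 6
Reactants: 10 (6E)-9-[(4-methoxyphenyl)methoxy]-2,2,6-trimethylnon-6-enoic acid
Product: 12 (6E)-N-methoxy-9-[(4-methoxyphenyl)methoxy]-N,2,2,6-tetramethylnon-6-enamide, via acid chloride 11 (not isolated)
Conditions: 1-chloro-N,N,2-trimethylprop-1-en-1-amine (Ghosez reagent), CH2Cl2, 0 °C → rt; then MeNH(OMe)·HCl, pyridine, 0 °C → rt
Reagents that add atoms: N,O-dimethylhydroxylamine hydrochloride CNOC.Cl
Why: Weinreb amide formation through an acid chloride made under neutral, HCl-free conditions spares the acid-sensitive benzylic ether and the alkene even though the acid is α-quaternary.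

Step 7
Reactants: 12 (6E)-N-methoxy-9-[(4-methoxyphenyl)methoxy]-N,2,2,6-tetramethylnon-6-enamide; 13 prop-1-yn-1-ylmagnesium bromide
Product: 14 (9E)-12-[(4-methoxyphenyl)methoxy]-5,5,9-trimethyldodec-9-en-2-yn-4-one
Conditions: 13 (0.5 M in THF, 3 equiv), THF, 0 → 40 °C; cold 1 M HCl
Reagents that add atoms: none
Why: Weinreb ketone synthesis stops at the ynone because the magnesium-chelated tetrahedral adduct only collapses on work-up, and it gives an achiral ketone ready for asymmetric reduction.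

Step 8
Reactants: 14 (9E)-12-[(4-methoxyphenyl)methoxy]-5,5,9-trimethyldodec-9-en-2-yn-4-one
Product: 15 (4S,9E)-12-[(4-methoxyphenyl)methoxy]-5,5,9-trimethyldodec-9-en-2-yn-4-ol
Conditions: Ru[(S,S)-TsDPEN](p-cymene) (preformed 16-electron amido complex, 2 mol%), propan-2-ol, 25 °C
Reagents that add atoms: none
Why: Noyori asymmetric transfer hydrogenation with the (S,S)-Ru catalyst delivers hydride from propan-2-ol to one carbonyl face with the alkyne held by a CH–π contact, so the first stereocentre of the route (target C-4) is set as the (4S)-propargylic alcohol without touching alkyne or alkene.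

Step 9
Reactants: 15 (4S,9E)-12-[(4-methoxyphenyl)methoxy]-5,5,9-trimethyldodec-9-en-2-yn-4-ol
Product: 16 tert-butyl({(4S,9E)-12-[(4-methoxyphenyl)methoxy]-5,5,9-trimethyldodec-9-en-2-yn-4-yl}oxy)dimethylsilane
Conditions: TBSOTf, 2,6-lutidine, CH2Cl2, 0 °C
Reagents that add atoms: tert-butyldimethylsilyl trifluoromethanesulfonate CC(C)(C)[Si](C)(C)OS(=O)(=O)C(F)(F)F
Why: O-silylation with the silyl triflate is fast enough for the hindered neopentyl-type carbinol and does not affect the stereocentre.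

Step 10
Reactants: 16 tert-butyl({(4S,9E)-12-[(4-methoxyphenyl)methoxy]-5,5,9-trimethyldodec-9-en-2-yn-4-yl}oxy)dimethylsilane
Product: 18 tert-butyl({(2E,4R,9E)-2-iodo-12-[(4-methoxyphenyl)methoxy]-5,5,9-trimethyldodeca-2,9-dien-4-yl}oxy)dimethylsilane, via alkenyl-ZrCp2Cl species 17 (not isolated)
Conditions: Cp2Zr(H)Cl (2.5 equiv), THF, rt → 50 °C; then I2, 0 °C; aq. Na2S2O3
Reagents that add atoms: iodine I-I
Why: Hydrozirconation–iodination adds H–Zr syn with Zr on the methyl-bearing alkyne carbon remote from the bulky silyloxy centre and iodinolysis with retention gives the (2E)-iodoalkene with the target C2=C3 geometry (the carbinol is untouched; its descriptor becomes R only through changed CIP priorities).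

Step 11
Reactants: 18 tert-butyl({(2E,4R,9E)-2-iodo-12-[(4-methoxyphenyl)methoxy]-5,5,9-trimethyldodeca-2,9-dien-4-yl}oxy)dimethylsilane
Product: 19 (3E,9R,10E)-9-[(tert-butyldimethylsilyl)oxy]-11-iodo-4,8,8-trimethyldodeca-3,10-dien-1-ol
Conditions: DDQ, CH2Cl2/pH 7 buffer (10:1), 0 °C
Reagents that add atoms: none
Why: Oxidative cleavage of the 4-methoxybenzyl ether by DDQ (benzylic hydride abstraction, then hydrolysis) frees the primary alcohol without affecting the iodoalkene, the silyl ether or the alkenes.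

Step 12
Reactants: 19 (3E,9R,10E)-9-[(tert-butyldimethylsilyl)oxy]-11-iodo-4,8,8-trimethyldodeca-3,10-dien-1-ol
Product: 20 (3E,9R,10E)-9-[(tert-butyldimethylsilyl)oxy]-11-iodo-4,8,8-trimethyldodeca-3,10-dienal
Conditions: Dess–Martin periodinane, pyridine, CH2Cl2, 0 °C; used crude at once
Reagents that add atoms: none
Why: Dess–Martin oxidation under buffered non-basic conditions gives the β,γ-unsaturated aldehyde without migration of the alkene into conjugation.

Step 13
Reactants: 20 (3E,9R,10E)-9-[(tert-butyldimethylsilyl)oxy]-11-iodo-4,8,8-trimethyldodeca-3,10-dienal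
Product: 22 (2E,4R,9E)-4-[(tert-butyldimethylsilyl)oxy]-2,5,5,9-tetramethylcycloundeca-2,9-dien-1-ol as a mixture of C-1 epimers, via alkenyl-CrCl2 species 21 (not isolated)
Conditions: CrCl2 (10 equiv), NiCl2 (0.1 equiv), degassed DMSO/THF (3:1), rt, 20 added by syringe pump over 12 h (2 mM final); then H2O
Reagents that add atoms: none
Why: In the Nozaki–Hiyama–Kishi reaction NiCl2-catalysed activation of the C–I bond and transfer to divalent chromium gives an alkenylchromium that keeps the (E) geometry and adds only to the aldehyde under high dilution, closing the 11-membered ring; the new C-1 centre forms without control and is erased in step 14.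

Step 14
Reactants: 22 (2E,4R,9E)-4-[(tert-butyldimethylsilyl)oxy]-2,5,5,9-tetramethylcycloundeca-2,9-dien-1-ol as a mixture of C-1 epimers
Product: 23 (2E,4R,9E)-4-[(tert-butyldimethylsilyl)oxy]-2,5,5,9-tetramethylcycloundeca-2,9-dien-1-one
Conditions: Dess–Martin periodinane, pyridine, CH2Cl2, 0 °C → rt
Reagents that add atoms: none
Why: Dess–Martin oxidation of the allylic alcohol converges both C-1 epimers on one enone under mild buffered conditions.

Step 15
Reactants: 23 (2E,4R,9E)-4-[(tert-butyldimethylsilyl)oxy]-2,5,5,9-tetramethylcycloundeca-2,9-dien-1-one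
Product: 24 (1R,2E,4R,9E)-4-[(tert-butyldimethylsilyl)oxy]-2,5,5,9-tetramethylcycloundeca-2,9-dien-1-ol
Conditions: ketoreductase (R-selective, NADPH-dependent), NADP+ (cat.), propan-2-ol (10% v/v), KH2PO4/K2HPO4 buffer pH 7.0, MgSO4 (2 mM), DMSO (10% v/v), 30 °C
Reagents that add atoms: none
Why: Enzymatic carbonyl reduction by a ketoreductase delivers the NADPH hydride to a single face of the C-1 ketone in the enzyme pocket (1,2-reduction only), so (1R) is set under catalyst control independent of the remote C-4 centre while propan-2-ol recycles the cofactor.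

Step 16
Reactants: 24 (1R,2E,4R,9E)-4-[(tert-butyldimethylsilyl)oxy]-2,5,5,9-tetramethylcycloundeca-2,9-dien-1-ol; 25 4-acetoxybenzoyl chloride
Product: 26 (1R,2E,4R,9E)-4-[(tert-butyldimethylsilyl)oxy]-2,5,5,9-tetramethylcycloundeca-2,9-dien-1-yl 4-(acetyloxy)benzoate
Conditions: 25 (2 equiv), pyridine, CH2Cl2, 0 °C → rt
Reagents that add atoms: none
Why: O-acylation by the acid chloride (nucleophilic acyl substitution) occurs at oxygen with retention at C-1, and C-4 is blocked as its silyl ether.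

Step 17
Reactants: 26 (1R,2E,4R,9E)-4-[(tert-butyldimethylsilyl)oxy]-2,5,5,9-tetramethylcycloundeca-2,9-dien-1-yl 4-(acetyloxy)benzoate
Product: 27 (1R,2E,4R,9E)-4-hydroxy-2,5,5,9-tetramethylcycloundeca-2,9-dien-1-yl 4-(acetyloxy)benzoate
Conditions: HF·pyridine, pyridine, THF, 0 °C → rt, 24 h
Reagents that add atoms: none
Why: Buffered HF cleaves the hindered silyl ether by fluoride attack at silicon without hydrolysing either ester or ionising the allylic positions.

Step 18
Reactants: 27 (1R,2E,4R,9E)-4-hydroxy-2,5,5,9-tetramethylcycloundeca-2,9-dien-1-yl 4-(acetyloxy)benzoate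
Product: 28 (1R,2E,4R,9E)-4-hydroxy-2,5,5,9-tetramethylcycloundeca-2,9-dien-1-yl 4-hydroxybenzoate
Conditions: lipase (immobilised Candida antarctica lipase B), n-BuOH (5 equiv), t-BuOMe, 40 °C
Reagents that add atoms: none
Why: Lipase-catalysed transesterification passes the unhindered aryl acetate to butanol but does not accept the hindered secondary benzoate or the neopentyl-type C-4 alcohol, so the phenol is freed under neutral conditions.

## Compound list

1 | tert-butyldimethyl(pent-4-yn-1-yloxy)silane | C#CCCCO[Si](C)(C)C(C)(C)C | starting material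
2 | oxirane | C1CO1 | starting material
3 | [(1E)-5-[(tert-butyldimethylsilyl)oxy]-2-methylpent-1-en-1-yl]dimethylalane | C[Al](C)/C=C(\C)CCCO[Si](C)(C)C(C)(C)C | intermediate
4 | (3E)-7-[(tert-butyldimethylsilyl)oxy]-4-methylhept-3-en-1-ol | OCC/C=C(\C)CCCO[Si](C)(C)C(C)(C)C | intermediate
5 | tert-butyl({(4E)-7-[(4-methoxyphenyl)methoxy]-4-methylhept-4-en-1-yl}oxy)dimethylsilane | COc1ccc(COCC/C=C(\C)CCCO[Si](C)(C)C(C)(C)C)cc1 | intermediate
6 | (4E)-7-[(4-methoxyphenyl)methoxy]-4-methylhept-4-en-1-ol | COc1ccc(COCC/C=C(\C)CCCO)cc1 | intermediate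
7 | 1-({[(3E)-7-iodo-4-methylhept-3-en-1-yl]oxy}methyl)-4-methoxybenzene | COc1ccc(COCC/C=C(\C)CCCI)cc1 | intermediate
8 | 2-methylpropanoic acid (isobutyric acid) | CC(C)C(=O)O | starting material
9 | dilithium 2-methylprop-1-ene-1,1-bis(olate) | CC(C)=C(O[Li])O[Li] | intermediate
10 | (6E)-9-[(4-methoxyphenyl)methoxy]-2,2,6-trimethylnon-6-enoic acid | COc1ccc(COCC/C=C(\C)CCCC(C)(C)C(=O)O)cc1 | intermediate
11 | (6E)-9-[(4-methoxyphenyl)methoxy]-2,2,6-trimethylnon-6-enoyl chloride | COc1ccc(COCC/C=C(\C)CCCC(C)(C)C(=O)Cl)cc1 | intermediate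
12 | (6E)-N-methoxy-9-[(4-methoxyphenyl)methoxy]-N,2,2,6-tetramethylnon-6-enamide | COc1ccc(COCC/C=C(\C)CCCC(C)(C)C(=O)N(C)OC)cc1 | intermediate
13 | prop-1-yn-1-ylmagnesium bromide | CC#C[Mg]Br | starting material
14 | (9E)-12-[(4-methoxyphenyl)methoxy]-5,5,9-trimethyldodec-9-en-2-yn-4-one | COc1ccc(COCC/C=C(\C)CCCC(C)(C)C(=O)C#CC)cc1 | intermediate
15 | (4S,9E)-12-[(4-methoxyphenyl)methoxy]-5,5,9-trimethyldodec-9-en-2-yn-4-ol | CC#C[C@@H](O)C(C)(C)CCC/C(C)=C/CCOCc1ccc(OC)cc1 | intermediate
16 | tert-butyl({(4S,9E)-12-[(4-methoxyphenyl)methoxy]-5,5,9-trimethyldodec-9-en-2-yn-4-yl}oxy)dimethylsilane | CC#C[C@@H](O[Si](C)(C)C(C)(C)C)C(C)(C)CCC/C(C)=C/CCOCc1ccc(OC)cc1 | intermediate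
17 | chlorobis(cyclopentadienyl)[(2E,4R,9E)-4-[(tert-butyldimethylsilyl)oxy]-12-[(4-methoxyphenyl)methoxy]-5,5,9-trimethyldodeca-2,9-dien-2-yl]zirconium | C/C(=C\[C@@H](O[Si](C)(C)C(C)(C)C)C(C)(C)CCC/C(C)=C/CCOCc1ccc(OC)cc1)[Zr](Cl)(C1C=CC=C1)C1C=CC=C1 | intermediate
18 | tert-butyl({(2E,4R,9E)-2-iodo-12-[(4-methoxyphenyl)methoxy]-5,5,9-trimethyldodeca-2,9-dien-4-yl}oxy)dimethylsilane | I/C(C)=C/[C@@H](O[Si](C)(C)C(C)(C)C)C(C)(C)CCC/C(C)=C/CCOCc1ccc(OC)cc1 | intermediate
19 | (3E,9R,10E)-9-[(tert-butyldimethylsilyl)oxy]-11-iodo-4,8,8-trimethyldodeca-3,10-dien-1-ol | I/C(C)=C/[C@@H](O[Si](C)(C)C(C)(C)C)C(C)(C)CCC/C(C)=C/CCO | intermediate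
20 | (3E,9R,10E)-9-[(tert-butyldimethylsilyl)oxy]-11-iodo-4,8,8-trimethyldodeca-3,10-dienal | I/C(C)=C/[C@@H](O[Si](C)(C)C(C)(C)C)C(C)(C)CCC/C(C)=C/CC=O | intermediate
21 | dichloro[(2E,4R,9E)-4-[(tert-butyldimethylsilyl)oxy]-5,5,9-trimethyl-12-oxododeca-2,9-dien-2-yl]chromium | C/C(=C\[C@@H](O[Si](C)(C)C(C)(C)C)C(C)(C)CCC/C(C)=C/CC=O)[Cr](Cl)Cl | intermediate
22 | (2E,4R,9E)-4-[(tert-butyldimethylsilyl)oxy]-2,5,5,9-tetramethylcycloundeca-2,9-dien-1-ol, mixture of C-1 epimers | C/C1=C\CC(O)/C(C)=C/[C@@H](O[Si](C)(C)C(C)(C)C)C(C)(C)CCC1 | intermediate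
23 | (2E,4R,9E)-4-[(tert-butyldimethylsilyl)oxy]-2,5,5,9-tetramethylcycloundeca-2,9-dien-1-one | C/C1=C\CC(=O)/C(C)=C/[C@@H](O[Si](C)(C)C(C)(C)C)C(C)(C)CCC1 | intermediate
24 | (1R,2E,4R,9E)-4-[(tert-butyldimethylsilyl)oxy]-2,5,5,9-tetramethylcycloundeca-2,9-dien-1-ol | C/C1=C\C[C@@H](O)/C(C)=C/[C@@H](O[Si](C)(C)C(C)(C)C)C(C)(C)CCC1 | intermediate
25 | 4-acetoxybenzoyl chloride | CC(=O)Oc1ccc(cc1)C(=O)Cl | starting material
26 | (1R,2E,4R,9E)-4-[(tert-butyldimethylsilyl)oxy]-2,5,5,9-tetramethylcycloundeca-2,9-dien-1-yl 4-(acetyloxy)benzoate | C/C1=C\C[C@@H](OC(=O)c2ccc(OC(C)=O)cc2)/C(C)=C/[C@@H](O[Si](C)(C)C(C)(C)C)C(C)(C)CCC1 | intermediate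
27 | (1R,2E,4R,9E)-4-hydroxy-2,5,5,9-tetramethylcycloundeca-2,9-dien-1-yl 4-(acetyloxy)benzoate | C/C1=C\C[C@@H](OC(=O)c2ccc(OC(C)=O)cc2)/C(C)=C/[C@@H](O)C(C)(C)CCC1 | intermediate
28 | (1R,2E,4R,9E)-4-hydroxy-2,5,5,9-tetramethylcycloundeca-2,9-dien-1-yl 4-hydroxybenzoate (CNP0264320.1) | C/C1=C\C[C@@H](OC(=O)c2ccc(O)cc2)/C(C)=C/[C@@H](O)C(C)(C)CCC1 | target

## Step count and risks

Total steps: 18. Longest linear sequence: 18 steps (1 → 28; 2, 8, 13 and 25 are bought).

The three steps most likely to fail, in route order (step 13 is the riskiest):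

**Step 10, hydrozirconation–iodination of a hindered internal alkyne.** Conversion may be slow or the regiochemistry may erode. The fallback sets out from 16 and comes back at 18. Copper-catalysed formal hydroboration (CuCl 5 mol%, PCy3, NaOtBu, B2pin2, MeOH, THF, rt) adds H and boron syn across the alkyne, with boron on the methyl-bearing carbon remote from the silyloxy carbon. This gives the (2Z)-alkenyl pinacolboronate F1. Iododeboronation with retention (NaOH then I2, THF/H2O, 0 °C) then gives 18.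

**Step 13, Nozaki–Hiyama–Kishi macrocyclisation of the labile β,γ-unsaturated aldehyde.** Oligomerisation or aldehyde isomerisation may win over ring closure. The fallback sets out from 16 and comes back at 22, so neither the iodoalkene nor an organochromium is needed.
- DDQ (CH2Cl2/pH 7 buffer) removes the 4-methoxybenzyl group and gives the alkynol F2.
- Dess–Martin oxidation (pyridine buffer) gives the ynal F3.
- A nickel-catalysed reductive alkyne–aldehyde macrocyclisation (Ni(cod)2, zerovalent nickel, 20 mol%; IMes; Et3SiH; THF; syringe pump; rt) forms the C1–C2 bond at the methyl-bearing alkyne carbon with syn delivery of H to C-3. It gives the macrocyclic triethylsilyl ether F4 as C-1 epimers.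
- PPTS in MeOH at 0 °C removes only the triethylsilyl group and gives 22.

**Step 15, ketoreductase reduction of a bulky lipophilic macrocyclic enone.** No enzyme of the panel may accept 23 with useful selectivity. The fallback sets out from 22 and comes back at 26; steps 14 and 15 are skipped. The C-1 epimers of 22 are separated on silica. The (1R) epimer is 24 and is acylated as in step 16. The (1S) epimer F5 is esterified with 4-acetoxybenzoic acid under Mitsunobu conditions (PPh3, DIAD, toluene, 0 °C → rt), which inverts C-1 by SN2 and gives 26.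

## Further compounds

F1 | step 10 | tert-butyl({(2Z,4R,9E)-12-[(4-methoxyphenyl)methoxy]-5,5,9-trimethyl-2-(4,4,5,5-tetramethyl-1,3,2-dioxaborolan-2-yl)dodeca-2,9-dien-4-yl}oxy)dimethylsilane | C/C(B1OC(C)(C)C(C)(C)O1)=C\[C@@H](O[Si](C)(C)C(C)(C)C)C(C)(C)CCC/C(C)=C/CCOCc1ccc(OC)cc1
F2 | step 13 | (3E,9S)-9-[(tert-butyldimethylsilyl)oxy]-4,8,8-trimethyldodec-3-en-10-yn-1-ol | CC#C[C@@H](O[Si](C)(C)C(C)(C)C)C(C)(C)CCC/C(C)=C/CCO
F3 | step 13 | (3E,9S)-9-[(tert-butyldimethylsilyl)oxy]-4,8,8-trimethyldodec-3-en-10-ynal | CC#C[C@@H](O[Si](C)(C)C(C)(C)C)C(C)(C)CCC/C(C)=C/CC=O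
F4 | step 13 | tert-butyldimethyl{[(1R,2E,7E)-2,8,11,11-tetramethyl-4-[(triethylsilyl)oxy]cycloundeca-2,7-dien-1-yl]oxy}silane, mixture of epimers at the triethylsilyloxy carbon | C/C1=C\CC(O[Si](CC)(CC)CC)/C(C)=C/[C@@H](O[Si](C)(C)C(C)(C)C)C(C)(C)CCC1
F5 | step 15 | (1S,2E,4R,9E)-4-[(tert-butyldimethylsilyl)oxy]-2,5,5,9-tetramethylcycloundeca-2,9-dien-1-ol | C/C1=C\C[C@H](O)/C(C)=C/[C@@H](O[Si](C)(C)C(C)(C)C)C(C)(C)CCC1
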